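## Retrosynthetic overview
1. Target **15** ← global removal of the 7-O-MOM and 3'-O-TBS groups ← cross-metathesis of an allyl arene to the prenyl arene.
2. The 3'-OH/4'-OMe pair comes from IBX ortho-hydroxylation of a 4'-phenol. The resulting catechol is differentiated by sterics (silylate the unhindered 3'-OH, methylate the hindered 4'-OH).
3. The key C–C bond, aryl–C5' (ortho to the 4'-O), forms by an aromatic Claisen [3,3]-sigmatropic rearrangement of a 4'-O-allyl ether.
4. Both arenes and the chromanone ring come pre-formed in cheap, natural (2S)-liquiritigenin, which supplies the only stereocenter. No ring is built and C2 is never touched.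

Assumption: (2S)-liquiritigenin (natural flavanone, from licorice) is purchasable, and C2 keeps its configuration under the mild base and short heating used below.

## Route

**Step 1**
Reactants: **1** (2S)-liquiritigenin; **2** chloromethyl methyl ether
Product: **3** (2S)-7-(methoxymethoxy)-2-(4-hydroxyphenyl)chroman-4-one
Conditions: MOMCl (1.05 equiv), K2CO3 (1.0 equiv), acetone, 0 °C → rt
Reagents that add atoms: MOMCl, ClCOC
Why: The 7-OH (para to the C=O) is the most acidic phenol, so one equivalent of base gives selective O-alkylation (Williamson-type). The MOM group masks it through the Claisen and later steps. C2 is untouched.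

**Step 2**
Reactants: **3**; **4** allyl bromide
Product: **5** (2S)-2-(4-allyloxyphenyl)-7-(methoxymethoxy)chroman-4-one
Conditions: allyl bromide (1.5 equiv), K2CO3, acetone, 55 °C
Reagents that add atoms: allyl bromide, C=CCBr
Why: The only free phenol (4'-OH) is O-allylated under mild carbonate conditions (Williamson ether synthesis). This sets up the aryl allyl ether for [3,3] rearrangement.

**Step 3**
Reactants: **5**
Product: **6** (2S)-2-(3-allyl-4-hydroxyphenyl)-7-(methoxymethoxy)chroman-4-one
Conditions: o-dichlorobenzene, 190 °C (microwave or sealed tube), 30–60 min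
Reagents that add atoms: none
Why: Aromatic Claisen rearrangement, a suprafacial [3,3] shift of the aryl allyl ether. The para position is blocked by the chromanone C2, so the allyl group goes to the ortho carbon (C3') and the ring rearomatizes to the phenol. C2 is remote and is not involved.

**Step 4**
Reactants: **6**; **7** IBX (2-iodoxybenzoic acid)
Product: **8** (2S)-2-(3-allyl-4,5-dihydroxyphenyl)-7-(methoxymethoxy)chroman-4-one
Conditions: IBX (1.3 equiv), DMF, rt; then aq. Na2S2O4, rt
Reagents that add atoms: IBX, O=C1OI(=O)(O)c2ccccc12 (source of the new O)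
Why: Phenol-directed ortho-oxygenation by IBX goes to the free ortho carbon (C5'), giving the o-quinone. Dithionite then reduces it to the catechol. The product is a 3-allylcatechol in which the two OH groups are sterically different.

**Step 5**
Reactants: **8**; **9** tert-butyldimethylsilyl chloride
Product: **10** (2S)-2-[3-allyl-4-hydroxy-5-(tert-butyldimethylsilyloxy)phenyl]-7-(methoxymethoxy)chroman-4-one
Conditions: TBSCl (1.1 equiv), imidazole, DMF, 0 °C
Reagents that add atoms: TBSCl, CC(C)(C)[Si](C)(C)Cl
Why: The bulky silyl chloride reacts at the unhindered 3'-OH. The 4'-OH, flanked by the allyl group and the neighbouring OR, stays free. This is steric discrimination in silyl-ether formation.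

**Step 6**
Reactants: **10**; **11** iodomethane
Product: **12** (2S)-2-[3-allyl-5-(tert-butyldimethylsilyloxy)-4-methoxyphenyl]-7-(methoxymethoxy)chroman-4-one
Conditions: MeI (3 equiv), K2CO3, acetone, 45 °C
Reagents that add atoms: MeI, CI
Why: Williamson O-methylation of the remaining phenol gives the 4'-OMe. The mild base leaves the TBS and MOM ethers and C2 intact.

**Step 7**
Reactants: **12**; **13** 2-methyl-2-butene
Product: **14** (2S)-2-[3-(3-methylbut-2-enyl)-5-(tert-butyldimethylsilyloxy)-4-methoxyphenyl]-7-(methoxymethoxy)chroman-4-one
Conditions: Grubbs II (5 mol%), 2-methyl-2-butene (20 equiv), CH2Cl2, 40 °C, sealed tube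
Reagents that add atoms: 2-methyl-2-butene, CC=C(C)C (supplies the =CMe2 terminus)
Why: Olefin cross-metathesis converts the terminal allyl alkene to the trisubstituted prenyl alkene; the excess trisubstituted alkene drives the exchange and ethylene is lost. No free phenols are present to poison the catalyst, and the flavanone C=O is inert.

**Step 8**
Reactants: **14**
Product: **15** erylatissin C, (2S)-7-hydroxy-2-[3-hydroxy-4-methoxy-5-(3-methylbut-2-enyl)phenyl]chroman-4-one
Conditions: 3 M HCl, THF/MeOH (1:2), 45 °C
Reagents that add atoms: none
Why: Acid hydrolysis removes the MOM acetal and the aryl TBS ether together. Protonolysis of silyl and acetal ethers is not expected to open the flavanone ring or touch the 4'-OMe. The prenyl alkene is meta to the new 3'-OH and cannot cyclize onto it.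

## Checks
- **Structure:** The target carries a 7-OH chromanone, a B ring with 3'-OH, 4'-OMe and 5'-prenyl, and (2S) configuration. The SMILES of **15** matches the given one.
- **Atom balance:**

  | Compound | Formula |
  |---|---|
  | 1 | C15H12O4 |
  | 3 | C17H16O5 |
  | 5, 6 | C20H20O5 |
  | 8 | C20H20O6 |
  | 10 | C26H34O6Si |
  | 12 | C27H36O6Si |
  | 14 | C29H40O6Si |
  | 15 | C21H22O5 |

  Step 8 removes the MOM group (C2H4O net) and the TBS group (C6H14Si), leaving C21H22O5.
- **Stereochemistry:** C2 is present in 1 and never touched. The configuration was checked against the SMILES and is (S) in 1 and 15.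

## Compound list
1 | (2S)-liquiritigenin | Oc1ccc(cc1)[C@@H]2CC(=O)c3ccc(O)cc3O2 | starting material
2 | chloromethyl methyl ether | ClCOC | starting material (reagent)
3 | (2S)-7-O-MOM-liquiritigenin | Oc1ccc(cc1)[C@@H]2CC(=O)c3ccc(OCOC)cc3O2 | intermediate
4 | allyl bromide | C=CCBr | starting material (reagent)
5 | (2S)-4'-O-allyl-7-O-MOM-liquiritigenin | C=CCOc1ccc(cc1)[C@@H]2CC(=O)c3ccc(OCOC)cc3O2 | intermediate
6 | (2S)-3'-allyl-4'-hydroxy-7-O-MOM flavanone | C=CCc1cc(ccc1O)[C@@H]2CC(=O)c3ccc(OCOC)cc3O2 | intermediate
7 | IBX | O=C1OI(=O)(O)c2ccccc12 | starting material (reagent)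
8 | (2S)-5'-allyl-3',4'-dihydroxy-7-O-MOM flavanone | C=CCc1cc(cc(O)c1O)[C@@H]2CC(=O)c3ccc(OCOC)cc3O2 | intermediate
9 | tert-butyldimethylsilyl chloride | CC(C)(C)[Si](C)(C)Cl | starting material (reagent)
10 | 3'-O-TBS-4'-hydroxy-5'-allyl-7-O-MOM flavanone | C=CCc1cc(cc(O[Si](C)(C)C(C)(C)C)c1O)[C@@H]2CC(=O)c3ccc(OCOC)cc3O2 | intermediate
11 | iodomethane | CI | starting material (reagent)
12 | 3'-O-TBS-4'-OMe-5'-allyl-7-O-MOM flavanone | C=CCc1cc(cc(O[Si](C)(C)C(C)(C)C)c1OC)[C@@H]2CC(=O)c3ccc(OCOC)cc3O2 | intermediate
13 | 2-methyl-2-butene | CC=C(C)C | starting material (reagent)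
14 | 3'-O-TBS-4'-OMe-5'-prenyl-7-O-MOM flavanone | CC(C)=CCc1cc(cc(O[Si](C)(C)C(C)(C)C)c1OC)[C@@H]2CC(=O)c3ccc(OCOC)cc3O2 | intermediate
15 | erylatissin C | COc1c(O)cc([C@@H]2CC(=O)c3ccc(O)cc3O2)cc1CC=C(C)C | target

## Totals
Total steps: 8. Longest linear sequence: 8 (from 1).

## Three steps most likely to fail
1. **Step 3 (thermal Claisen).** C2 can racemize by retro-oxa-Michael ring opening at 190 °C, and the product can decompose.
   - Fallback: avoid the pericyclic heating. Brominate the 4'-phenol ortho (NBS) on the 7-O-MOM flavanone, then do a Pd-catalysed Stille coupling with allyltributyltin at 80 °C.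
2. **Step 7 (cross-metathesis).** Yields can be low, and the allyl arene can isomerize to the propenyl arene.
   - Fallback: introduce the prenyl group directly. Make the 1,1-dimethylpropargyl ether (3-chloro-3-methylbut-1-yne, K2CO3, CuI) in place of the allyl ether, semihydrogenate it to the 1,1-dimethylallyl ether, and let the Claisen deliver the normal prenyl group.
3. **Step 4 (IBX ortho-hydroxylation).** Over-oxidation or low regioselectivity is possible.
   - Fallback: switch to ortho-formylation of the Claisen phenol (MgCl2, Et3N, paraformaldehyde) at the free ortho carbon, followed by a Dakin oxidation (H2O2, NaOH) to the same catechol.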